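Conventions: compound numbers are those of the steps and the compound list. Ar = 3-methoxy-4-(triisopropylsilyloxy)phenyl. The furofuran is numbered C1, C2, O3, C4, C5, C6, O7, C8 and the dihydrobenzofuran with primes. Ring A is the aryl group on C2, ring B the benzo ring of the dihydrobenzofuran, ring C the aryl group on C2'.

## Analysis of the target

The target 26 is a 3,7-dioxabicyclo[3.3.0]octane (furofuran) that carries a 4-hydroxy-3-methoxyphenyl group (ring A) on C2 and, on C6, ring B of a 7'-methoxy-2',3'-dihydrobenzofuran; C2' bears a second 4-hydroxy-3-methoxyphenyl group (ring C) and C3' a hydroxymethyl group. It has six stereocentres, all S: C1 and C5 form the cis ring fusion, H2 and H6 lie on the convex face with H1 and H5 so that both aryl groups are endo, and the C2' aryl and C3' hydroxymethyl groups are cis. Both relationships are the less stable ones (exo,exo furofurans and trans dihydrobenzofurans are the stable forms), so every centre has to be set under kinetic control and kept away from equilibrating conditions. The sensitive points are the three benzylic C–O bonds (C2–O3, C6–O7, C2'–O1'), each para to an oxygen donor: acid ionises them and hydrogenolysis can cleave them; two phenols and a primary alcohol must be carried protected. The two stereochemical units are separated by the flat ring B and cannot control one another, so each must be made as a single enantiomer and the two joined late. The strategy rests on the tetrahydrofuran ring C1–C2–O3–C4–C5: its O3–C4 unit is formaldehyde in disguise, flanked by benzylic C2 and by C5, which is alpha to C6. Once C6 is the carbonyl of a butyrolactone (C6, O7, C8, C1, C5), the carbons C1, C2 and C5 are an aryl cyclopropane fused to that lactone, with C2 as donor and C5 as acceptor carbon.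

## Retrosynthetic reasoning

O–Si bonds. The last disconnection removes three triisopropylsilyl ethers from 25. Silyl ethers are chosen over benzyl ethers because fluoride cleaves them under nearly neutral conditions, whereas hydrogenolysis would have to spare three benzylic ring C–O bonds and acid would epimerise the endo aryl groups. The forward step only has to break Si–O bonds.

C6–H. The C6–H bond of 25 is cut to give lactol 24. A hydride adds to an oxocarbenium ion at C6 from the convex face of the cis-fused bicycle, which leaves ring B on the concave face. The second endo aryl group therefore comes from the shape of the bicycle; the forward step must ionise the lactol without ionising the benzylic ether at C2.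

C6–C5'. Cutting between C6 and ring B divides 24 into lactone 11 (C6 as carbonyl carbon) and aryllithium 23, made from bromide 22. This is the most convergent cut: it falls between the two stereochemical units, and the lactone carbonyl is at the oxidation level the reduction needs. The forward step must add once to the lactone.

C2–O3 and C4–C5 (key disconnection). The tetrahydrofuran ring of 11 is opened at C2–O3 and C4–C5, which releases formaldehyde 10 and joins C2 to C5 in cyclopropane lactone 9. This cut removes one ring, two bonds and two stereocentres together. It also turns the awkward endo aryl group into the exo aryl group of a bicyclo[3.1.0]hexanone, because the forward reaction opens the donor–acceptor bond with inversion at the benzylic carbon. The forward reaction must be a stereospecific formal [3+2] annulation.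

Cyclopropane. 9 is cut at the two cyclopropane bonds to the carbon alpha to the carbonyl, giving allylic diazoacetate 8. The (E)-alkene becomes the exo relation, the tether enforces cis fusion, and a chiral dirhodium carboxamidate sets the absolute configuration. 8 comes from alcohol 5 and bromoacetyl bromide 6 through bromoacetate 7; 5 comes from ester 4, made from silylated vanillin 2 (from vanillin 1) and triethyl phosphonoacetate 3.

C2'–C3'. Bromide 22 is the silyl ether of alcohol 21, the reduction product of cis ester 20. 20 is cut at C2'–C3': carbene insertion into the benzylic C–H bond of the aryl ether in diazo ester 19 forms this bond, closes the ring and sets both centres cis under catalyst control, from an achiral precursor.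

Diazo ester. 19 is traced through tosylhydrazone 18 to keto ester 17, cut between ring B and the keto carbon into aryl iodide 15 and dimethyl oxalate 16; iodine is exchanged for magnesium while the bromine needed later stays. 15 is the ether of phenol 14 and benzylic alcohol 12; 14 is the iodination product of 4-bromo-2-methoxyphenol 13, and 12 the reduction product of 2, so rings A and C both come from 1.

## Alternatives that were turned down

Alternative 1: The disconnection is the aryl ether bond O1'–C7a'. C2' and C3' would be set in the open chain by an auxiliary-controlled anti-aldol reaction and carried into alcohol A2. Its secondary benzylic hydroxyl group is then coupled to the triflate-bearing carbon of ring B with Pd(OAc)2, a bulky di-tert-butyl biaryl phosphine and Cs2CO3, to give dihydrobenzofuran A1.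
- For: only the O–H bond reacts, so both centres pass through unchanged and the cis relation follows from the anti-aldol. The absolute configuration rests on a stoichiometric auxiliary. No diazo compound is needed. Intramolecular C–O coupling of secondary alcohols is close to established practice, so its key step is less of a venture than the one chosen here.
- Against: the palladium alkoxide of A2 has a benzylic β-hydrogen and can undergo β-hydride elimination. The triflate sits between a methoxy group and a branched chain, which slows oxidative addition and reductive elimination. The sequence of aldol, auxiliary removal, reduction, protection, triflation and coupling is long.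
- Compared with the chosen strategy: A1 solves only two of six stereocentres. The endo,endo furofuran would still have to be built from the masked aldehyde of A1, on the most valuable intermediate and with no plan for the endo geometry. The chosen strategy places its risk on cheap ring A material before the fragments meet, creates the endo geometry by stereospecific inversion, and reaches the dihydrobenzofuran in fewer steps.

Alternative 2: The bond C3'–C3a' is made by ring contraction. Diazochromanone A4, reached by diazo transfer, is irradiated in an alcohol; nitrogen is lost, the ring B carbon migrates from the carbonyl carbon to the diazo carbon, and the ketene is trapped as cis ester A3.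
- For: the chromanone skeleton is easy to assemble and C2' is not touched by the rearrangement. A3 is, apart from the phenol protecting group, the same cis ester as 20, so on where it arrives the alternative is equal. It needs no chiral catalyst in the ring-forming step if A4 is enantiopure.
- Against: C3' is created only when the enol of the new ester is protonated, so the cis relation depends on kinetic protonation anti to the aryl group and on the absence of base afterwards. A 1,2-shift of the C2' hydrogen to the carbene carbon competes. The C2' centre of A4 is β to the ketone and can racemise by reversible retro-oxa-Michael ring opening under the basic diazo transfer. The aryl bromide must survive ultraviolet light.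
- Compared with the chosen strategy: it leaves the furofuran untouched as a problem. The chosen route sets both dihydrobenzofuran centres in one catalyst-controlled insertion from an achiral diazo ester and spends its novelty where the target is hardest.

Alternative 3: The second tetrahydrofuran ring is cut at O7–C6 and C5–C6. cis-Dihydrofuran A6, which holds C1, C2 and ring A, is combined with acetal A7 of the complete ring B aldehyde under a silyl triflate. The hydroxymethyl oxygen exchanges into the acetal, the enol ether carbon closes onto the oxocarbenium ion, and the released alcohol caps C4 to give bis-endo acetal A5; the C4 substituent is later removed by ionic reduction.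
- For: this cyclisation type is the closest precedent for endo,endo furofurans. It sets C5 and C6 in the bond-forming step without relying on a later reduction, and it joins the halves late. On these points it is stronger than the chosen strategy.
- Against: A6 is hard to obtain as one enantiomer, since the cis relation on a 2,3-dihydrofuran is usually reached by a thermal rearrangement without absolute control. A7 requires the cis-dihydrobenzofuran to be carried on to an aldehyde and re-protected. The C4 stereocentre is made only to be erased.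
- Compared with the chosen strategy: both routes expose ionisable benzylic ethers to Lewis acid twice, so the chosen strategy has no advantage there. It offers instead a catalytic enantioselective entry to the endo aryl group from the ordinary exo-aryl cyclopropane, a stable lactone as coupling partner, and a C4 that arrives at the right oxidation level.

Key step: step 7

Remark: the sense of induction of Rh2(4S-MPPIM)4 (step 6) and Rh2(R-PTTL)4 (step 13) is assumed by analogy with the parent (E)-cinnamyl diazoacetate and 2-(benzyloxy)phenyl diazoacetate; if either gives the mirror image, its enantiomeric catalyst is used, and the same holds for the prolinol catalyst of the fallback to step 7.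

## Steps

Step 1
Reactants: 1 vanillin (4-hydroxy-3-methoxybenzaldehyde)
Product: 2 3-methoxy-4-(triisopropylsilyloxy)benzaldehyde (ArCHO)
Conditions: TIPSCl, imidazole, DMF, rt
Reagents that add atoms: chlorotriisopropylsilane, CC(C)[Si](Cl)(C(C)C)C(C)C
Why: Phenol silylation; the triisopropylsilyl ether should survive hydride, organolithium and cold Lewis acid steps and is removed by fluoride at the end.

Step 2
Reactants: 2 ArCHO; 3 triethyl phosphonoacetate
Product: 4 ethyl (E)-3-Ar-prop-2-enoate
Conditions: NaH, THF, 0 °C → rt
Reagents that add atoms: none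
Why: Horner–Wadsworth–Emmons olefination; the stabilised phosphonate anion gives the (E)-alkene, whose geometry later becomes the exo position of the aryl group.

Step 3
Reactants: 4 ethyl (E)-3-Ar-prop-2-enoate
Product: 5 (E)-3-Ar-prop-2-en-1-ol
Conditions: i-Bu2AlH, CH2Cl2, −78 °C
Reagents that add atoms: none
Why: 1,2-Reduction of the conjugated ester by the aluminium hydride; alkene geometry and silyl ether are not affected.

Step 4
Reactants: 5 (E)-3-Ar-prop-2-en-1-ol; 6 bromoacetyl bromide
Product: 7 (E)-3-Ar-prop-2-enyl bromoacetate
Conditions: NaHCO3, MeCN, 0 °C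
Reagents that add atoms: none
Why: O-Acylation by the acid bromide; solid bicarbonate takes up HBr so that the electron-rich allylic alcohol does not ionise.

Step 5
Reactants: 7 (E)-3-Ar-prop-2-enyl bromoacetate
Product: 8 (E)-3-Ar-prop-2-enyl diazoacetate
Conditions: TsNHNHTs, DBU, THF, 0 °C
Reagents that add atoms: N,N'-ditosylhydrazine, Cc1ccc(cc1)S(=O)(=O)NNS(=O)(=O)c1ccc(C)cc1
Why: N-Alkylation of the ditosylhydrazine by the bromoacetate, then base-induced loss of two sulfinate ions (Bamford–Stevens-type elimination), gives the diazoacetate under mild conditions.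

Step 6
Reactants: 8 (E)-3-Ar-prop-2-enyl diazoacetate
Product: 9 (1R,5S,6S)-6-Ar-3-oxabicyclo[3.1.0]hexan-2-one (Ar exo)
Conditions: Rh2(4S-MPPIM)4 (1 mol%), CH2Cl2, reflux, slow addition of 8
Reagents that add atoms: none
Why: Enantioselective intramolecular cyclopropanation; the rhodium carbene adds to the (E)-alkene with retention of geometry, so Ar is trans to the lactone CH2 (exo) and the tether forces cis fusion. The chiral ligands, methyl 2-oxo-1-(3-phenylpropanoyl)imidazolidine-4-carboxylate, select the alkene face, and this carboxamidate is the one suited to trans-disubstituted allylic diazoacetates.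

Step 7
Reactants: 9 (1R,5S,6S)-6-Ar-3-oxabicyclo[3.1.0]hexan-2-one; 10 formaldehyde (monomer from cracked paraformaldehyde)
Product: 11 (1S,5S,6S)-6-Ar-3,7-dioxabicyclo[3.3.0]octan-2-one (Ar endo)
Conditions: CH2O (10, ca. 5 equiv, cold CH2Cl2 solution), Sn(OTf)2 (20 mol%), 4 Å MS, CH2Cl2, −78 → −30 °C
Reagents that add atoms: none
Why: Proposed new method: Sn(OTf)2 binds the lactone carbonyl of 9 and polarises the C1–C6 bond, the only cyclopropane bond that is both benzylic and alpha to the carbonyl and the one aligned with the carbonyl pi system, whereas C1–C5 lies in the lactone plane and C5–C6 has no acceptor. The oxygen of formaldehyde attacks C6 from the side opposite the departing enolate carbon (SN2-like, inversion), which gives a tin lactone enolate tethered to an oxocarbenium ion. The enolate carbon adds to the oxocarbenium carbon in an aldol-type 5-(enolexo)-endo-trig closure, formally disfavoured but usual for oxocarbenium electrophiles, and this forms C4–C5 and the tetrahydrofuran ring (target numbering). The closest known reaction is the Lewis acid catalysed formal [3+2] annulation of 2-arylcyclopropane-1,1-diesters with aldehydes, stereospecific with inversion at the donor carbon; new here are the single lactone acceptor, the bicyclic substrate and formaldehyde as partner. The benzylic centre is controlled by the configuration of C6 in 9 through inversion, so the exo aryl group becomes cis to the lactone methylene carbon and therefore endo. The ring-fusion centre alpha to the carbonyl is controlled by the untouched neighbouring bridgehead, since two five-membered rings can only be cis-fused. The step needs SN2-like opening in preference to ionisation to a free benzylic cation, and the low temperature, the mild divalent tin salt and the silyl ether (a weaker pi-donor than an alkyl ether) all work in that direction; ionisation could cost only the endo/exo selectivity and not enantiopurity, because the bridgehead bearing the lactone CH2 is never broken. Attack of activated formaldehyde on ring A is held back by the bulky silyl ether and a low monomer concentration.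

Step 8
Reactants: 2 ArCHO
Product: 12 [3-methoxy-4-(triisopropylsilyloxy)phenyl]methanol (ArCH2OH)
Conditions: NaBH4, MeOH, 0 °C
Reagents that add atoms: none
Why: Borohydride reduction of the aldehyde; it supplies ring C from the same intermediate as ring A.

Step 9
Reactants: 13 4-bromo-2-methoxyphenol
Product: 14 4-bromo-2-iodo-6-methoxyphenol
Conditions: NIS, TsOH·H2O (cat.), MeCN, 0 °C → rt
Reagents that add atoms: N-iodosuccinimide, O=C1CCC(=O)N1I
Why: Electrophilic aromatic iodination directed by the phenol; the para position is blocked by bromine, so only the free ortho position reacts.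

Step 10
Reactants: 14 4-bromo-2-iodo-6-methoxyphenol; 12 ArCH2OH
Product: 15 5-bromo-1-iodo-3-methoxy-2-(Ar-methoxy)benzene
Conditions: PPh3, DIAD, THF, 0 °C → rt
Reagents that add atoms: none
Why: Mitsunobu etherification of an acidic phenol with a primary benzylic alcohol; it avoids an unstable para-silyloxybenzyl halide.

Step 11
Reactants: 15 5-bromo-1-iodo-3-methoxy-2-(Ar-methoxy)benzene; 16 dimethyl oxalate
Product: 17 methyl 2-[5-bromo-3-methoxy-2-(Ar-methoxy)phenyl]-2-oxoacetate
Conditions: i-PrMgCl·LiCl, THF, −40 °C; then added to 16 (3 equiv), THF, −78 °C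
Reagents that add atoms: none
Why: Iodine–magnesium exchange is far faster than bromine–magnesium exchange and is assisted by the ortho ether oxygen; acylation of the aryl Grignard reagent by excess oxalate in the cold should stop at the keto ester.

Step 12
Reactants: 17 methyl 2-[5-bromo-3-methoxy-2-(Ar-methoxy)phenyl]-2-oxoacetate
Product: 19 methyl 2-[5-bromo-3-methoxy-2-(Ar-methoxy)phenyl]-2-diazoacetate, via tosylhydrazone 18 (not isolated)
Conditions: TsNHNH2, MeOH, 60 °C; then DBU, CH2Cl2, rt
Reagents that add atoms: p-toluenesulfonohydrazide, Cc1ccc(cc1)S(=O)(=O)NN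
Why: Condensation at the ketone carbonyl and Bamford–Stevens elimination of sulfinate give the aryl diazoacetate, a donor–acceptor diazo compound stable enough to purify.

Step 13
Reactants: 19 methyl 2-[5-bromo-3-methoxy-2-(Ar-methoxy)phenyl]-2-diazoacetate
Product: 20 methyl (2S,3R)-2-Ar-5-bromo-7-methoxy-2,3-dihydro-1-benzofuran-3-carboxylate (2,3-cis)
Conditions: Rh2(R-PTTL)4 (1 mol%), toluene, −78 °C
Reagents that add atoms: none
Why: Enantioselective intramolecular 1,5 C–H insertion of the rhodium carbene into the benzylic C–H bond of the aryl ether, which is activated by the ether oxygen and the electron-rich ring C. The concerted insertion gives the cis isomer as kinetic product, the N-phthaloyl-tert-leucinate ligands control both new centres (C2', C3'), and no base is present to epimerise the cis ester.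

Step 14
Reactants: 20 methyl (2S,3R)-2-Ar-5-bromo-7-methoxy-2,3-dihydro-1-benzofuran-3-carboxylate
Product: 21 [(2S,3S)-2-Ar-5-bromo-7-methoxy-2,3-dihydro-1-benzofuran-3-yl]methanol (2,3-cis)
Conditions: i-Bu2AlH, CH2Cl2, −78 → 0 °C
Reagents that add atoms: none
Why: Ester reduction by a Lewis acidic, non-basic hydride is faster than enolisation, so the cis relation is kept (the C3' descriptor changes only through the priority rules); the aryl bromide is inert.

Step 15
Reactants: 21 [(2S,3S)-2-Ar-5-bromo-7-methoxy-2,3-dihydro-1-benzofuran-3-yl]methanol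
Product: 22 (2S,3S)-2-Ar-5-bromo-7-methoxy-3-[(triisopropylsilyloxy)methyl]-2,3-dihydro-1-benzofuran
Conditions: TIPSCl, imidazole, DMAP (cat.), DMF, rt
Reagents that add atoms: chlorotriisopropylsilane, CC(C)[Si](Cl)(C(C)C)C(C)C
Why: Silylation of the primary alcohol removes the only acidic proton before lithiation and lets all three protecting groups fall in one final step.

Step 16
Reactants: 22 (2S,3S)-2-Ar-5-bromo-7-methoxy-3-[(triisopropylsilyloxy)methyl]-2,3-dihydro-1-benzofuran; 11 (1S,5S,6S)-6-Ar-3,7-dioxabicyclo[3.3.0]octan-2-one
Product: 24 (1S,5S,6S)-6-Ar-2-{(2S,3S)-2-Ar-7-methoxy-3-[(triisopropylsilyloxy)methyl]-2,3-dihydro-1-benzofuran-5-yl}-3,7-dioxabicyclo[3.3.0]octan-2-ol (numbering of 11; lactol as a mixture of anomers), via aryllithium 23 (not isolated)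
Conditions: t-BuLi (2 equiv), THF, −78 °C; then 11, −78 °C; AcOH quench at −78 °C
Reagents that add atoms: none
Why: Bromine–lithium exchange followed by 1,2-addition of the aryllithium to the γ-lactone; the lithium hemiketal should hold at −78 °C, which prevents a second addition. The carbon alpha to the carbonyl is a ring-fusion carbon and cannot epimerise by enolisation; the lactol (in equilibrium with its hydroxy ketone form) is used crude.

Step 17
Reactants: 24 lactol
Product: 25 (1S,2S,5S,6S)-2-Ar-6-{(2S,3S)-2-Ar-7-methoxy-3-[(triisopropylsilyloxy)methyl]-2,3-dihydro-1-benzofuran-5-yl}-3,7-dioxabicyclo[3.3.0]octane (numbering of the target)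
Conditions: Et3SiH, BF3·OEt2, CH2Cl2, −78 °C; Et3N quench at −78 °C
Reagents that add atoms: none
Why: Ionic hydrogenation of the lactol: BF3 ionises C6–OH to an oxocarbenium ion conjugated with ring B, and the silane delivers hydride to the convex face of the cis-fused bicycle, away from the C4 methylene on the concave side. H6 should therefore end cis to H5 and ring B endo (C6 = S); at −78 °C with a cold amine quench the benzylic ether at C2 should not ionise.

Step 18
Reactants: 25 tris(triisopropylsilyl) ether of the target
Product: 26 4-[(1S,2S,5S,6S)-6-[(2S,3S)-2-(4-hydroxy-3-methoxyphenyl)-3-(hydroxymethyl)-7-methoxy-2,3-dihydro-1-benzofuran-5-yl]-3,7-dioxabicyclo[3.3.0]octan-2-yl]-2-methoxyphenol (target)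
Conditions: Bu4NF, AcOH, THF, 0 °C → rt
Reagents that add atoms: none
Why: Fluoride-induced cleavage of two aryl silyl ethers and one alkyl silyl ether; acetic acid buffers the phenoxides, and since neither acid nor hydrogen is used the three benzylic C–O bonds and all six stereocentres are left alone.

## Compound list

1 | vanillin (4-hydroxy-3-methoxybenzaldehyde) | COc1cc(C=O)ccc1O | starting material
2 | 3-methoxy-4-(triisopropylsilyloxy)benzaldehyde | COc1cc(C=O)ccc1O[Si](C(C)C)(C(C)C)C(C)C | intermediate
3 | triethyl phosphonoacetate | CCOC(=O)CP(=O)(OCC)OCC | starting material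
4 | ethyl (E)-3-[3-methoxy-4-(triisopropylsilyloxy)phenyl]prop-2-enoate | CCOC(=O)/C=C/c1ccc(O[Si](C(C)C)(C(C)C)C(C)C)c(OC)c1 | intermediate
5 | (E)-3-[3-methoxy-4-(triisopropylsilyloxy)phenyl]prop-2-en-1-ol | OC/C=C/c1ccc(O[Si](C(C)C)(C(C)C)C(C)C)c(OC)c1 | intermediate
6 | bromoacetyl bromide | BrCC(Br)=O | starting material
7 | (E)-3-[3-methoxy-4-(triisopropylsilyloxy)phenyl]prop-2-enyl bromoacetate | BrCC(=O)OC/C=C/c1ccc(O[Si](C(C)C)(C(C)C)C(C)C)c(OC)c1 | intermediate
8 | (E)-3-[3-methoxy-4-(triisopropylsilyloxy)phenyl]prop-2-enyl diazoacetate | [N-]=[N+]=CC(=O)OC/C=C/c1ccc(O[Si](C(C)C)(C(C)C)C(C)C)c(OC)c1 | intermediate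
9 | (1R,5S,6S)-6-[3-methoxy-4-(triisopropylsilyloxy)phenyl]-3-oxabicyclo[3.1.0]hexan-2-one (aryl exo) | COc1cc([C@@H]2[C@@H]3[C@H]2COC3=O)ccc1O[Si](C(C)C)(C(C)C)C(C)C | intermediate
10 | formaldehyde (monomer; supplied as paraformaldehyde and cracked before use) | C=O | starting material
11 | (1S,5S,6S)-6-[3-methoxy-4-(triisopropylsilyloxy)phenyl]-3,7-dioxabicyclo[3.3.0]octan-2-one (aryl endo) | COc1cc([C@H]2OC[C@@H]3[C@H]2COC3=O)ccc1O[Si](C(C)C)(C(C)C)C(C)C | intermediate
12 | [3-methoxy-4-(triisopropylsilyloxy)phenyl]methanol | COc1cc(CO)ccc1O[Si](C(C)C)(C(C)C)C(C)C | intermediate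
13 | 4-bromo-2-methoxyphenol | COc1cc(Br)ccc1O | starting material
14 | 4-bromo-2-iodo-6-methoxyphenol | COc1cc(Br)cc(I)c1O | intermediate
15 | 5-bromo-1-iodo-3-methoxy-2-{[3-methoxy-4-(triisopropylsilyloxy)phenyl]methoxy}benzene | COc1cc(Br)cc(I)c1OCc1ccc(O[Si](C(C)C)(C(C)C)C(C)C)c(OC)c1 | intermediate
16 | dimethyl oxalate | COC(=O)C(=O)OC | starting material
17 | methyl 2-(5-bromo-3-methoxy-2-{[3-methoxy-4-(triisopropylsilyloxy)phenyl]methoxy}phenyl)-2-oxoacetate | COC(=O)C(=O)c1cc(Br)cc(OC)c1OCc1ccc(O[Si](C(C)C)(C(C)C)C(C)C)c(OC)c1 | intermediate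
18 | N-tosylhydrazone of 17 | COC(=O)C(=NNS(=O)(=O)c1ccc(C)cc1)c1cc(Br)cc(OC)c1OCc1ccc(O[Si](C(C)C)(C(C)C)C(C)C)c(OC)c1 | intermediate
19 | methyl 2-(5-bromo-3-methoxy-2-{[3-methoxy-4-(triisopropylsilyloxy)phenyl]methoxy}phenyl)-2-diazoacetate | COC(=O)C(=[N+]=[N-])c1cc(Br)cc(OC)c1OCc1ccc(O[Si](C(C)C)(C(C)C)C(C)C)c(OC)c1 | intermediate
20 | methyl (2S,3R)-5-bromo-7-methoxy-2-[3-methoxy-4-(triisopropylsilyloxy)phenyl]-2,3-dihydro-1-benzofuran-3-carboxylate (2,3-cis) | Brc1cc(OC)c2c(c1)[C@@H](C(=O)OC)[C@@H](c1ccc(O[Si](C(C)C)(C(C)C)C(C)C)c(OC)c1)O2 | intermediate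
21 | {(2S,3S)-5-bromo-7-methoxy-2-[3-methoxy-4-(triisopropylsilyloxy)phenyl]-2,3-dihydro-1-benzofuran-3-yl}methanol (2,3-cis) | Brc1cc(OC)c2c(c1)[C@@H](CO)[C@@H](c1ccc(O[Si](C(C)C)(C(C)C)C(C)C)c(OC)c1)O2 | intermediate
22 | (2S,3S)-5-bromo-7-methoxy-2-[3-methoxy-4-(triisopropylsilyloxy)phenyl]-3-[(triisopropylsilyloxy)methyl]-2,3-dihydro-1-benzofuran | Brc1cc(OC)c2c(c1)[C@@H](CO[Si](C(C)C)(C(C)C)C(C)C)[C@@H](c1ccc(O[Si](C(C)C)(C(C)C)C(C)C)c(OC)c1)O2 | intermediate
23 | 5-lithio analogue of 22 (aryllithium) | [Li]c1cc(OC)c2c(c1)[C@@H](CO[Si](C(C)C)(C(C)C)C(C)C)[C@@H](c1ccc(O[Si](C(C)C)(C(C)C)C(C)C)c(OC)c1)O2 | intermediate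
24 | (1S,5S,6S)-6-[3-methoxy-4-(triisopropylsilyloxy)phenyl]-2-{(2S,3S)-7-methoxy-2-[3-methoxy-4-(triisopropylsilyloxy)phenyl]-3-[(triisopropylsilyloxy)methyl]-2,3-dihydro-1-benzofuran-5-yl}-3,7-dioxabicyclo[3.3.0]octan-2-ol (lactol, both anomers) | COc1cc([C@H]2OC[C@@H]3[C@H]2COC3(O)c2cc(OC)c3c(c2)[C@@H](CO[Si](C(C)C)(C(C)C)C(C)C)[C@@H](c2ccc(O[Si](C(C)C)(C(C)C)C(C)C)c(OC)c2)O3)ccc1O[Si](C(C)C)(C(C)C)C(C)C | intermediate
25 | (1S,2S,5S,6S)-2-[3-methoxy-4-(triisopropylsilyloxy)phenyl]-6-{(2S,3S)-7-methoxy-2-[3-methoxy-4-(triisopropylsilyloxy)phenyl]-3-[(triisopropylsilyloxy)methyl]-2,3-dihydro-1-benzofuran-5-yl}-3,7-dioxabicyclo[3.3.0]octane | COc1cc([C@H]2OC[C@@H]3[C@H]2CO[C@@H]3c2cc(OC)c3c(c2)[C@@H](CO[Si](C(C)C)(C(C)C)C(C)C)[C@@H](c2ccc(O[Si](C(C)C)(C(C)C)C(C)C)c(OC)c2)O3)ccc1O[Si](C(C)C)(C(C)C)C(C)C | intermediate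
26 | 4-[(1S,2S,5S,6S)-6-[(2S,3S)-2-(4-hydroxy-3-methoxyphenyl)-3-(hydroxymethyl)-7-methoxy-2,3-dihydro-1-benzofuran-5-yl]-3,7-dioxabicyclo[3.3.0]octan-2-yl]-2-methoxyphenol | COc1cc([C@H]2OC[C@@H]3[C@H]2CO[C@@H]3c2cc(OC)c3c(c2)[C@@H](CO)[C@@H](c2ccc(O)c(OC)c2)O3)ccc1O | target

## Step count and least certain steps

Total: 18 steps. Longest linear sequence: 11 steps (1 → 2 → 12 → 15 → 17 → 19 → 20 → 21 → 22 → 24 → 25 → 26; steps 1, 8 and 10–18). The ring A branch (steps 1–7, then 16–18) has 10.

**Step 7 (key step, proposed new method).**
- What may go wrong: activation may be too weak, because one lactone carbonyl cannot chelate the Lewis acid as a 1,1-diester does. Forcing the opening would then bring loss of stereospecificity at the benzylic carbon through ionisation, or proton loss from the opened zwitterion. Formaldehyde is also a weak oxygen nucleophile and may polymerise or attack ring A.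
- Fallback (known chemistry): it sets out from alcohol 5 and comes back at lactone 11. MnO2 oxidises 5 to (E)-3-[3-methoxy-4-(triisopropylsilyloxy)phenyl]prop-2-enal F1. Iminium-catalysed cyclopropanation with dimethyl bromomalonate ((R)-α,α-diphenylprolinol trimethylsilyl ether, 2,6-lutidine, CH2Cl2) gives dimethyl (2R,3S)-3-formyl-2-[3-methoxy-4-(triisopropylsilyloxy)phenyl]cyclopropane-1,1-dicarboxylate F2. NaBH4 reduces the aldehyde and the alcohol closes onto the cis ester, giving methyl (1R,5S,6R)-6-[3-methoxy-4-(triisopropylsilyloxy)phenyl]-2-oxo-3-oxabicyclo[3.1.0]hexane-1-carboxylate F3. F3 is a cyclopropane-1,1-dicarbonyl compound, the class for which the Sn(OTf)2-catalysed aldehyde annulation with inversion is established; with 10 it should give methyl (1S,5S,6S)-6-[3-methoxy-4-(triisopropylsilyloxy)phenyl]-2-oxo-3,7-dioxabicyclo[3.3.0]octane-1-carboxylate F4. Krapcho dealkoxycarbonylation (LiCl, wet DMSO, 130 °C) removes the angular ester, and reprotonation can only give cis-fused 11.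

**Step 17.**
- What may go wrong: Lewis acid ionisation of an endo benzylic ether bond with reclosure to the more stable exo arrangement, or ionic hydrogenolysis of a benzylic C–O bond by excess silane.
- Fallback: it sets out from 24 and comes back at 25 without any cation. Corey–Bakshi–Shibata reduction of the hydroxy ketone form of 24 ((R)-2-methyl-CBS-oxazaborolidine, BH3·SMe2) gives (S)-{(3S,4S,5S)-4-(hydroxymethyl)-5-[3-methoxy-4-(triisopropylsilyloxy)phenyl]tetrahydrofuran-3-yl}{(2S,3S)-7-methoxy-2-[3-methoxy-4-(triisopropylsilyloxy)phenyl]-3-[(triisopropylsilyloxy)methyl]-2,3-dihydro-1-benzofuran-5-yl}methanol F9. Selective sulfonylation of the primary hydroxyl group (TsCl, Et3N, cold) gives its primary p-toluenesulfonate F10. NaH then closes O7–C8 by SN2 at the primary carbon, with retention at C6, to give 25.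

**Step 16.**
- What may go wrong: enolisation of the lactone by the hindered aryllithium (loss of conversion), or opening of the lithium hemiketal followed by a second addition or epimerisation alpha to the ketone.
- Fallback: it sets out from 11 and comes back at 25. Me(MeO)NH·HCl with i-PrMgCl opens 11 to (3S,4S,5S)-4-(hydroxymethyl)-N-methoxy-5-[3-methoxy-4-(triisopropylsilyloxy)phenyl]-N-methyltetrahydrofuran-3-carboxamide F6. Et3SiCl and imidazole give its triethylsilyl ether F7. Aryllithium 23 adds once to F7 through the chelated tetrahedral intermediate to give {(3S,4S,5S)-5-[3-methoxy-4-(triisopropylsilyloxy)phenyl]-4-[(triethylsilyloxy)methyl]tetrahydrofuran-3-yl}{(2S,3S)-7-methoxy-2-[3-methoxy-4-(triisopropylsilyloxy)phenyl]-3-[(triisopropylsilyloxy)methyl]-2,3-dihydro-1-benzofuran-5-yl}methanone F8. Reductive etherification of the silyloxy ketone under the conditions of step 17 gives 25.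

**Step 13.**
- What may go wrong: incomplete enantio- or cis-selectivity, because the methoxy group ortho to the ether oxygen changes the conformation of the benzyloxy group in the insertion transition state; diversion through an oxonium ylide at the ether oxygen is also possible.
- Fallback: enantiopurity is secured by separation of diastereomers. It sets out from 21 of insufficient purity and comes back at enantiopure 21. Esterification with (R)-O-methylmandelic acid (DCC, DMAP) gives {(2S,3S)-5-bromo-7-methoxy-2-[3-methoxy-4-(triisopropylsilyloxy)phenyl]-2,3-dihydro-1-benzofuran-3-yl}methyl (R)-2-methoxy-2-phenylacetate F5, which is freed from its diastereomers by crystallisation or chromatography. LiBH4 then cleaves the ester to return 21.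

Further compounds
F1 | step 7 | (E)-3-[3-methoxy-4-(triisopropylsilyloxy)phenyl]prop-2-enal | O=C/C=C/c1ccc(O[Si](C(C)C)(C(C)C)C(C)C)c(OC)c1
F2 | step 7 | dimethyl (2R,3S)-3-formyl-2-[3-methoxy-4-(triisopropylsilyloxy)phenyl]cyclopropane-1,1-dicarboxylate | COc1cc([C@@H]2C(C(=O)OC)(C(=O)OC)[C@H]2C=O)ccc1O[Si](C(C)C)(C(C)C)C(C)C
F3 | step 7 | methyl (1R,5S,6R)-6-[3-methoxy-4-(triisopropylsilyloxy)phenyl]-2-oxo-3-oxabicyclo[3.1.0]hexane-1-carboxylate | COc1cc([C@@H]2[C@]3(C(=O)OC)[C@H]2COC3=O)ccc1O[Si](C(C)C)(C(C)C)C(C)C
F4 | step 7 | methyl (1S,5S,6S)-6-[3-methoxy-4-(triisopropylsilyloxy)phenyl]-2-oxo-3,7-dioxabicyclo[3.3.0]octane-1-carboxylate | COc1cc([C@H]2OC[C@]3(C(=O)OC)[C@H]2COC3=O)ccc1O[Si](C(C)C)(C(C)C)C(C)C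
F5 | step 13 | {(2S,3S)-5-bromo-7-methoxy-2-[3-methoxy-4-(triisopropylsilyloxy)phenyl]-2,3-dihydro-1-benzofuran-3-yl}methyl (R)-2-methoxy-2-phenylacetate | Brc1cc(OC)c2c(c1)[C@@H](COC(=O)[C@H](OC)c1ccccc1)[C@@H](c1ccc(O[Si](C(C)C)(C(C)C)C(C)C)c(OC)c1)O2
F6 | step 16 | (3S,4S,5S)-4-(hydroxymethyl)-N-methoxy-5-[3-methoxy-4-(triisopropylsilyloxy)phenyl]-N-methyltetrahydrofuran-3-carboxamide | COc1cc([C@H]2OC[C@@H](C(=O)N(C)OC)[C@H]2CO)ccc1O[Si](C(C)C)(C(C)C)C(C)C
F7 | step 16 | (3S,4S,5S)-N-methoxy-5-[3-methoxy-4-(triisopropylsilyloxy)phenyl]-N-methyl-4-[(triethylsilyloxy)methyl]tetrahydrofuran-3-carboxamide | COc1cc([C@H]2OC[C@@H](C(=O)N(C)OC)[C@H]2CO[Si](CC)(CC)CC)ccc1O[Si](C(C)C)(C(C)C)C(C)C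
F8 | step 16 | {(3S,4S,5S)-5-[3-methoxy-4-(triisopropylsilyloxy)phenyl]-4-[(triethylsilyloxy)methyl]tetrahydrofuran-3-yl}{(2S,3S)-7-methoxy-2-[3-methoxy-4-(triisopropylsilyloxy)phenyl]-3-[(triisopropylsilyloxy)methyl]-2,3-dihydro-1-benzofuran-5-yl}methanone | COc1cc([C@H]2OC[C@@H](C(=O)c3cc(OC)c4c(c3)[C@@H](CO[Si](C(C)C)(C(C)C)C(C)C)[C@@H](c3ccc(O[Si](C(C)C)(C(C)C)C(C)C)c(OC)c3)O4)[C@H]2CO[Si](CC)(CC)CC)ccc1O[Si](C(C)C)(C(C)C)C(C)C
F9 | step 17 | (S)-{(3S,4S,5S)-4-(hydroxymethyl)-5-[3-methoxy-4-(triisopropylsilyloxy)phenyl]tetrahydrofuran-3-yl}{(2S,3S)-7-methoxy-2-[3-methoxy-4-(triisopropylsilyloxy)phenyl]-3-[(triisopropylsilyloxy)methyl]-2,3-dihydro-1-benzofuran-5-yl}methanol | COc1cc([C@H]2OC[C@@H]([C@H](O)c3cc(OC)c4c(c3)[C@@H](CO[Si](C(C)C)(C(C)C)C(C)C)[C@@H](c3ccc(O[Si](C(C)C)(C(C)C)C(C)C)c(OC)c3)O4)[C@H]2CO)ccc1O[Si](C(C)C)(C(C)C)C(C)C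
F10 | step 17 | primary p-toluenesulfonate of F9 | COc1cc([C@H]2OC[C@@H]([C@H](O)c3cc(OC)c4c(c3)[C@@H](CO[Si](C(C)C)(C(C)C)C(C)C)[C@@H](c3ccc(O[Si](C(C)C)(C(C)C)C(C)C)c(OC)c3)O4)[C@H]2COS(=O)(=O)c2ccc(C)cc2)ccc1O[Si](C(C)C)(C(C)C)C(C)C
A1 | alternative 1 | (2S,3S)-2-(4-benzyloxy-3-methoxyphenyl)-3-[(tert-butyldimethylsilyloxy)methyl]-5-(1,3-dioxolan-2-yl)-7-methoxy-2,3-dihydro-1-benzofuran (2,3-cis) | O1CCOC1c1cc(OC)c2c(c1)[C@@H](CO[Si](C)(C)C(C)(C)C)[C@@H](c1ccc(OCc3ccccc3)c(OC)c1)O2
A2 | alternative 1 | 2-[(1S,2S)-1-(4-benzyloxy-3-methoxyphenyl)-3-(tert-butyldimethylsilyloxy)-1-hydroxypropan-2-yl]-4-(1,3-dioxolan-2-yl)-6-methoxyphenyl trifluoromethanesulfonate | O1CCOC1c1cc(OC)c(OS(=O)(=O)C(F)(F)F)c(c1)[C@@H](CO[Si](C)(C)C(C)(C)C)[C@H](O)c1ccc(OCc3ccccc3)c(OC)c1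
A3 | alternative 2 | methyl (2S,3R)-2-(4-benzyloxy-3-methoxyphenyl)-5-bromo-7-methoxy-2,3-dihydro-1-benzofuran-3-carboxylate (2,3-cis) | Brc1cc(OC)c2c(c1)[C@@H](C(=O)OC)[C@@H](c1ccc(OCc3ccccc3)c(OC)c1)O2
A4 | alternative 2 | (2R)-2-(4-benzyloxy-3-methoxyphenyl)-6-bromo-3-diazo-8-methoxy-2,3-dihydro-4H-chromen-4-one | COc1cc(Br)cc2C(=O)C(=[N+]=[N-])[C@@H](c3ccc(OCc4ccccc4)c(OC)c3)Oc12
A5 | alternative 3 | bis-endo 2-(4-benzyloxy-3-methoxyphenyl)-4-methoxy-6-[(2S,3S)-3-(acetoxymethyl)-2-(4-benzyloxy-3-methoxyphenyl)-7-methoxy-2,3-dihydro-1-benzofuran-5-yl]-3,7-dioxabicyclo[3.3.0]octane | COc1cc([C@H]2O[C@H](OC)[C@@H]3[C@H]2CO[C@@H]3c2cc(OC)c3c(c2)[C@@H](COC(C)=O)[C@@H](c2ccc(OCc4ccccc4)c(OC)c2)O3)ccc1OCc1ccccc1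
A6 | alternative 3 | [(2S,3S)-2-(4-benzyloxy-3-methoxyphenyl)-2,3-dihydrofuran-3-yl]methanol (2,3-cis) | COc1cc([C@H]2OC=C[C@H]2CO)ccc1OCc1ccccc1
A7 | alternative 3 | [(2S,3S)-2-(4-benzyloxy-3-methoxyphenyl)-5-(dimethoxymethyl)-7-methoxy-2,3-dihydro-1-benzofuran-3-yl]methyl acetate | COC(OC)c1cc(OC)c2c(c1)[C@@H](COC(C)=O)[C@@H](c1ccc(OCc3ccccc3)c(OC)c1)O2
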